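**Strategy.** The pyran ring is opened retrosynthetically at the aryl ether bond C8a–O1. C8a lies para to C6, so carrying the C6 side chain as a formyl group turns a fluoride on C8a into an SNAr leaving group. Because C3=C4 of the pyran ring must be cis, only a Z-styrenyl carbinol can close. The key step couples sensitised E-to-Z isomerisation with alkoxide ring closure in one flask. It converts the E-configured Heck product of (S)-linalool and 3-bromo-4-fluorobenzaldehyde (tertiary allylic alcohol, ortho-fluorostyrene, para-formyl) into the chromene, leaving the linalool stereocentre (C2) untouched. Methylenation, hydroboration–Suzuki coupling, allylic hydroxylation and desilylation complete the target.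

Key step: step 2

Assumption (chemistry): (S)-(+)-linalool 1 is used at high enantiomeric purity. No bond to its carbinol carbon is made or broken, so the target inherits that purity, and the descriptor stays S because the priority order O > alkenyl carbon > CH2 > CH3 holds from 1 to 13.

**Step 1**
Reactants: 1 (S)-linalool; 2 3-bromo-4-fluorobenzaldehyde
Product: 3 (S,E)-4-fluoro-3-(3-hydroxy-3,7-dimethylocta-1,6-dien-1-yl)benzaldehyde
Conditions: Pd(OAc)2 (2 mol%), P(o-tol)3 (6 mol%), Et3N (2 equiv), MeCN, 85 °C
Reagents that add atoms: none
Why: Mizoroki–Heck arylation places the aryl group on the unhindered terminal vinyl carbon, and since the carbinol carbon bears no hydrogen, β-hydride elimination can only use the benzylic hydrogen and should give the E-styrene, while the trisubstituted alkene, aldehyde, C–F bond and stereocentre are not involved.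

**Step 2**
Reactants: 3 (S,E)-4-fluoro-3-(3-hydroxy-3,7-dimethylocta-1,6-dien-1-yl)benzaldehyde
Product: 5 (S)-2-methyl-2-(4-methylpent-3-en-1-yl)-2H-chromene-6-carbaldehyde, via Z-alkenol 4 (not isolated)
Conditions: fac-Ir(ppy)3 (1 mol%), Cs2CO3 (2 equiv), dry degassed DMSO (0.03 M), blue LEDs (450 nm), 45 °C, argon
Reagents that add atoms: none
Why: Energy transfer from the triplet state of photoexcited fac-Ir(ppy)3 to the styrenyl alkene of 3 gives a twisted triplet that decays to both geometries, and Z-alkenol 4, whose aryl ring is twisted out of conjugation by the ortho fluorine and the quaternary carbinol, accepts energy less well and so builds up. In 4 the carbinol oxygen lies next to C8a, and its caesium alkoxide adds ipso to the C–F carbon, the negative charge of the Meisenheimer adduct being taken up by the para formyl group before fluoride leaves. The closest known reaction types are sensitised E-to-Z isomerisation of styrenes and intramolecular SNAr etherification of para-formyl aryl fluorides, run here in one flask. The pyran ring closes by six-membered ipso addition–elimination (6-exo-trig with respect to the C8a=C8 bond), making only the C8a–O1 bond. No stereocentre is formed, and C2 keeps the S configuration of linalool because none of its bonds is broken. The step needs geometric and site selectivity, secured by the E alkoxide being unable to span the trans alkene while irreversible closure keeps draining 4 from the photostationary mixture, by fluoride being the only leaving group and para to the only acceptor, and by a weak, sparingly soluble base, dilution and exclusion of oxygen, which hold back intermolecular attack and singlet-oxygen ene reaction at the trisubstituted alkene.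

**Step 3**
Reactants: 5 (S)-2-methyl-2-(4-methylpent-3-en-1-yl)-2H-chromene-6-carbaldehyde
Product: 6 (S)-6-ethenyl-2-methyl-2-(4-methylpent-3-en-1-yl)-2H-chromene
Conditions: Ph3PCH3Br, KOtBu, THF, 0 °C to rt
Reagents that add atoms: methyltriphenylphosphonium bromide, C[P+](c1ccccc1)(c1ccccc1)c1ccccc1.[Br-]
Why: Wittig methylenation of a non-enolisable aryl aldehyde with the unstabilised ylide should be clean, since nothing else in 5 is electrophilic and the chromene and C2 are inert to the ylide.

**Step 4**
Reactants: 7 3-bromocatechol
Product: 8 1-bromo-2,3-bis(tert-butyldimethylsilyloxy)benzene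
Conditions: TBSCl (2.5 equiv), imidazole (5 equiv), DMF, rt
Reagents that add atoms: tert-butyldimethylsilyl chloride, CC(C)(C)[Si](C)(C)Cl
Why: Imidazole-mediated silylation of both phenols is routine, and silyl ethers are chosen because fluoride removes them at the end without acid, strong base or hydrogen, which the chromene, allylic alcohol and alkenes would not tolerate.

**Step 5**
Reactants: 6 (S)-6-ethenyl-2-methyl-2-(4-methylpent-3-en-1-yl)-2H-chromene; 8 1-bromo-2,3-bis(tert-butyldimethylsilyloxy)benzene
Product: 10 (S)-6-{2-[2,3-bis(tert-butyldimethylsilyloxy)phenyl]ethyl}-2-methyl-2-(4-methylpent-3-en-1-yl)-2H-chromene, via B-alkyl-9-BBN adduct 9 (not isolated)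
Conditions: 9-BBN (1.2 equiv), THF, 0 °C to rt; then 8, Pd(OAc)2 (3 mol%), SPhos (6 mol%), K3PO4·H2O (3 equiv), THF, 60 °C
Reagents that add atoms: none
Why: Anti-Markovnikov hydroboration with 9-BBN should select the monosubstituted vinyl group over the trisubstituted chain alkene and the hindered cis C3=C4 alkene next to quaternary C2, and the primary alkylborane then undergoes B-alkyl Suzuki–Miyaura coupling with 8, the bulky electron-rich phosphine coping with the ortho silyloxy group and the mild hydrated phosphate sparing the aryl silyl ethers.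

**Step 6**
Reactants: 10 (S)-6-{2-[2,3-bis(tert-butyldimethylsilyloxy)phenyl]ethyl}-2-methyl-2-(4-methylpent-3-en-1-yl)-2H-chromene
Product: 12 (E)-5-[(S)-6-{2-[2,3-bis(tert-butyldimethylsilyloxy)phenyl]ethyl}-2-methyl-2H-chromen-2-yl]-2-methylpent-2-en-1-ol, via enal 11 (not isolated)
Conditions: SeO2 (0.3 equiv), t-BuOOH (3 equiv), CH2Cl2, 0 °C to rt; aqueous work-up; then NaBH4, CeCl3·7H2O, MeOH, 0 °C
Reagents that add atoms: selenium dioxide, O=[Se]=O (delivers the oxygen atom); tert-butyl hydroperoxide, CC(C)(C)OO (re-oxidant that restocks it)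
Why: Riley allylic oxidation (ene reaction, then [2,3]-sigmatropic shift) should hydroxylate the methyl group trans to the chain of the gem-dimethyl terminus with E geometry, the chromene alkene having no allylic hydrogen because C2 is quaternary, and Luche reduction returns the over-oxidised enal 11 to the alcohol without touching the alkenes.

**Step 7**
Reactants: 12 (E)-5-[(S)-6-{2-[2,3-bis(tert-butyldimethylsilyloxy)phenyl]ethyl}-2-methyl-2H-chromen-2-yl]-2-methylpent-2-en-1-ol
Product: 13 3-{2-[(S)-2-[(E)-5-hydroxy-4-methylpent-3-en-1-yl]-2-methyl-2H-chromen-6-yl]ethyl}benzene-1,2-diol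
Conditions: Bu4NF (2.5 equiv), AcOH (2.5 equiv), THF, 0 °C, argon
Reagents that add atoms: none
Why: Fluoride desilylation cleaves both aryl Si–O bonds, and the acetic acid buffer under argon keeps the liberated catechol protonated and unoxidised while the allylic alcohol, both alkenes and C2 are unaffected.

**Compound list**

1 | (S)-linalool, (S)-3,7-dimethylocta-1,6-dien-3-ol | CC(C)=CCC[C@@](O)(C)C=C | starting material
2 | 3-bromo-4-fluorobenzaldehyde | O=Cc1ccc(F)c(Br)c1 | starting material
3 | (S,E)-4-fluoro-3-(3-hydroxy-3,7-dimethylocta-1,6-dien-1-yl)benzaldehyde | CC(C)=CCC[C@@](O)(C)/C=C/c1cc(C=O)ccc1F | intermediate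
4 | (S,Z)-4-fluoro-3-(3-hydroxy-3,7-dimethylocta-1,6-dien-1-yl)benzaldehyde (Z-alkenol) | CC(C)=CCC[C@@](O)(C)/C=C\c1cc(C=O)ccc1F | intermediate
5 | (S)-2-methyl-2-(4-methylpent-3-en-1-yl)-2H-chromene-6-carbaldehyde | CC(C)=CCC[C@@]1(C)C=Cc2cc(C=O)ccc2O1 | intermediate
6 | (S)-6-ethenyl-2-methyl-2-(4-methylpent-3-en-1-yl)-2H-chromene | CC(C)=CCC[C@@]1(C)C=Cc2cc(C=C)ccc2O1 | intermediate
7 | 3-bromocatechol, 3-bromobenzene-1,2-diol | Oc1cccc(Br)c1O | starting material
8 | 1-bromo-2,3-bis(tert-butyldimethylsilyloxy)benzene | CC(C)(C)[Si](C)(C)Oc1cccc(Br)c1O[Si](C)(C)C(C)(C)C | intermediate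
9 | 9-{2-[(S)-2-methyl-2-(4-methylpent-3-en-1-yl)-2H-chromen-6-yl]ethyl}-9-borabicyclo[3.3.1]nonane (B-alkyl-9-BBN adduct) | CC(C)=CCC[C@@]1(C)C=Cc2cc(CCB3C4CCCC3CCC4)ccc2O1 | intermediate
10 | (S)-6-{2-[2,3-bis(tert-butyldimethylsilyloxy)phenyl]ethyl}-2-methyl-2-(4-methylpent-3-en-1-yl)-2H-chromene | CC(C)=CCC[C@@]1(C)C=Cc2cc(CCc3cccc(O[Si](C)(C)C(C)(C)C)c3O[Si](C)(C)C(C)(C)C)ccc2O1 | intermediate
11 | (E)-5-[(S)-6-{2-[2,3-bis(tert-butyldimethylsilyloxy)phenyl]ethyl}-2-methyl-2H-chromen-2-yl]-2-methylpent-2-enal (enal) | C/C(=C\CC[C@@]1(C)C=Cc2cc(CCc3cccc(O[Si](C)(C)C(C)(C)C)c3O[Si](C)(C)C(C)(C)C)ccc2O1)C=O | intermediate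
12 | (E)-5-[(S)-6-{2-[2,3-bis(tert-butyldimethylsilyloxy)phenyl]ethyl}-2-methyl-2H-chromen-2-yl]-2-methylpent-2-en-1-ol | C/C(=C\CC[C@@]1(C)C=Cc2cc(CCc3cccc(O[Si](C)(C)C(C)(C)C)c3O[Si](C)(C)C(C)(C)C)ccc2O1)CO | intermediate
13 | 3-{2-[(S)-2-[(E)-5-hydroxy-4-methylpent-3-en-1-yl]-2-methyl-2H-chromen-6-yl]ethyl}benzene-1,2-diol (CNP0267525.1) | C/C(=C\CC[C@@]1(C)C=Cc2cc(CCc3cccc(O)c3O)ccc2O1)CO | target

**Step count and risks**

Total steps: 7. Longest linear sequence: 6 steps (steps 1, 2, 3, 5, 6, 7).

Steps most likely to fail:

1. Step 2. Closure of the Z alkoxide may be slower than intermolecular attack of alkoxide on the formyl group or on the C–F carbon of a second molecule. Continued sensitisation of the chromene could also open and re-close the pyran ring electrocyclically and erode the enantiopurity. Fallback: the coupled funnel is given up for two separate operations, setting out from 3 and returning at 5. Irradiation of 3 with fac-Ir(ppy)3 in MeCN at rt without base should give a Z-enriched mixture, from which Z-alkenol 4 is separated by chromatography and the E isomer re-irradiated. Isolated 4 is then closed in the dark with NaH in THF at 0 °C to rt, so the chromene never meets light and no alkoxide coexists with excited sensitiser. This fallback makes no compound outside the list (F0).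

2. Step 6. Oxidation may run on to the enal and beyond, compete at the internal allylic methylene, or be accompanied by attack of electrophilic selenium on the electron-rich chromene alkene. Fallback: setting out from 10 and returning at 12, the isopropylidene terminus is exchanged by cross-metathesis with methacrolein (second-generation Hoveyda–Grubbs catalyst, CH2Cl2, 40 °C), which should give the E-enal 11 directly with loss of 2-methylpropene. The cis C3=C4 alkene next to quaternary C2 should be a poor metathesis partner. Luche reduction (NaBH4, CeCl3·7H2O, MeOH, 0 °C) then gives 12. This fallback makes no compound outside the list (F0).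

3. Step 5. The aryl silyl ethers may be lost under the basic aqueous conditions, and coupling at the hindered ortho-silyloxy bromide may be slow enough for protodeboronation or β-hydride elimination of the alkylborane to take over. Fallback: a base-free Negishi coupling, setting out from 6 and returning at 10. Hydroboration of 6 with 9-BBN (via 9) followed by oxidation with NaBO3·4H2O gives the primary alcohol 2-[(S)-2-methyl-2-(4-methylpent-3-en-1-yl)-2H-chromen-6-yl]ethan-1-ol F1. Appel iodination (I2, PPh3, imidazole, CH2Cl2, 0 °C) gives (S)-6-(2-iodoethyl)-2-methyl-2-(4-methylpent-3-en-1-yl)-2H-chromene F2. Zinc insertion (Zn dust, LiCl, THF, rt) gives {2-[(S)-2-methyl-2-(4-methylpent-3-en-1-yl)-2H-chromen-6-yl]ethyl}zinc iodide F3. F3 is coupled with 8 (Pd(OAc)2, SPhos, THF, rt to 40 °C) to give 10, with no base present to threaten the silyl ethers.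

**Further compounds**

F0 | step 2 | none | none
F0 | step 6 | none | none
F1 | step 5 | 2-[(S)-2-methyl-2-(4-methylpent-3-en-1-yl)-2H-chromen-6-yl]ethan-1-ol | CC(C)=CCC[C@@]1(C)C=Cc2cc(CCO)ccc2O1
F2 | step 5 | (S)-6-(2-iodoethyl)-2-methyl-2-(4-methylpent-3-en-1-yl)-2H-chromene | CC(C)=CCC[C@@]1(C)C=Cc2cc(CCI)ccc2O1
F3 | step 5 | {2-[(S)-2-methyl-2-(4-methylpent-3-en-1-yl)-2H-chromen-6-yl]ethyl}zinc iodide | CC(C)=CCC[C@@]1(C)C=Cc2cc(CC[Zn]I)ccc2O1
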